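**Plan**

1. The target has a central ring C, a 1,2,3,5-tetraoxygenated benzene. The oxygens at C1 and C3 each carry ring B of a ring A–ring B biaryl, the oxygen at C2 carries ring D (3,4,5-trihydroxyphenyl), and C5 bears a free OH. Rings A are the outer 2,4,6-trihydroxyphenyl groups.
2. Retrosynthetic cuts, in order: the sixteen O–CH3 bonds of a permethyl ether; the aryl–O bond between ring D and the C2 oxygen of ring C; the C1–O and C3–O bonds of ring C; the ring A–ring B biaryl bond.
3. Enabling feature: C1 and C3 of ring C both stand beta to the C5 oxygen. In a cyclohexadienone with C5 as the carbonyl and C2 masked as a dimethyl ketal they are vinylogous acyl carbons, so bromides placed there are replaced by aryloxides through addition–elimination.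
4. Forward: a dibromo quinone monoketal (ring C) is made in two steps and the ring A–ring B phenol in three (bromination, Suzuki coupling, Dakin oxidation). Two phenoxides are joined to the ketal, ring C is rearomatised by hydrolysis and reduction, its unhindered hydroxyl is methylated, ring D is attached to the hindered hydroxyl by copper catalysis, and all methyl ethers are cleaved.
5. No ring is built; all six rings come from commercial benzenes. The target has no stereocentre and its biaryl axes are not stereogenic because ring A is symmetric about the axis, so no stereocontrol is needed.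

Key step: step 6

Remark on numbering: in the dienones, C1 (carbonyl), C3/C5 and C4 (ketal) correspond to C5, C1/C3 and C2 of ring C.

**Route**

Step 1
Reactants: 1 2,6-dibromoanisole (1,3-dibromo-2-methoxybenzene)
Product: 3 3,5-dibromo-4-methoxyphenol, via aryl pinacol boronate 2 (not isolated)
Conditions: [Ir(OMe)(cod)]2 (1.5 mol%), 4,4'-di-tert-butyl-2,2'-bipyridine (3 mol%), B2pin2 (1.0 equiv), THF, 80 °C; volatiles removed; then Oxone, acetone/H2O, 0 °C to rt
Reagents that add atoms: Oxone (potassium peroxymonosulfate, gives the oxygen of the new OH), SMILES [K+].[O-]S(=O)(=O)OO; bis(pinacolato)diboron (its boron and pinacol stay only in intermediate 2), SMILES CC1(C)OB(B2OC(C)(C)C(C)(C)O2)OC1(C)C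
Why: Iridium-catalysed C–H borylation is governed by sterics, so only C4–H, the one ring C–H without an ortho substituent, is borylated while the aryl bromides are left alone, and ipso-oxidation of the boronate by Oxone gives the phenol in the same flask (one-pot C–H borylation/oxidation).

Step 2
Reactants: 3 3,5-dibromo-4-methoxyphenol
Product: 4 3,5-dibromo-4,4-dimethoxycyclohexa-2,5-dien-1-one
Conditions: PhI(OAc)2 (1.1 equiv), MeOH, 0 °C
Reagents that add atoms: methanol, SMILES CO
Why: Oxidative dearomatisation of a para-methoxyphenol by trivalent iodine, in which methanol is captured at the methoxy-bearing para carbon to give the quinone monoketal with both bromides beta to the carbonyl.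

Step 3
Reactants: 5 2,4,6-trimethoxybenzaldehyde
Product: 6 3-bromo-2,4,6-trimethoxybenzaldehyde
Conditions: NBS (1.0 equiv), MeCN, 0 °C to rt
Reagents that add atoms: N-bromosuccinimide, SMILES O=C1CCC(=O)N1Br
Why: Electrophilic aromatic bromination at C3, which is ortho to two methoxy groups and para to the third, with the formyl group and the first bromine damping the ring enough that one equivalent of NBS should stop at the monobromide.

Step 4
Reactants: 6 3-bromo-2,4,6-trimethoxybenzaldehyde; 7 2,4,6-trimethoxyphenylboronic acid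
Product: 8 2,2',4,4',6,6'-hexamethoxybiphenyl-3-carbaldehyde
Conditions: Pd(OAc)2 (5 mol%), SPhos (10 mol%), K3PO4 (3 equiv), toluene/H2O (10:1), 100 °C, 7 (2 equiv, added in two portions), argon
Reagents that add atoms: none
Why: Suzuki–Miyaura coupling, for which SPhos-ligated zerovalent palladium is an established catalyst when four ortho substituents flank the new biaryl bond; the formyl group makes the crowded bromide less electron-rich for oxidative addition and excess boronic acid offsets protodeboronation.

Step 5
Reactants: 8 2,2',4,4',6,6'-hexamethoxybiphenyl-3-carbaldehyde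
Product: 10 2,2',4,4',6,6'-hexamethoxybiphenyl-3-ol, via biaryl formate 9 (not isolated)
Conditions: 30% aq. H2O2 (1.5 equiv), H2SO4 (cat.), MeOH, 0 °C to rt
Reagents that add atoms: hydrogen peroxide, SMILES OO
Why: Acid-catalysed Dakin oxidation (Baeyer–Villiger-type migration of the very electron-rich 2,6-dimethoxyaryl group to oxygen), the aryl formate being methanolysed in the same flask, as is routine for turning 2,4,6-trimethoxybenzaldehydes into the phenols.

Step 6
Reactants: 4 3,5-dibromo-4,4-dimethoxycyclohexa-2,5-dien-1-one; 10 2,2',4,4',6,6'-hexamethoxybiphenyl-3-ol (2.3 equiv)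
Product: 12 3,5-bis[(2,2',4,4',6,6'-hexamethoxybiphenyl-3-yl)oxy]-4,4-dimethoxycyclohexa-2,5-dien-1-one, via monoaryloxy bromodienone ketal 11 (not isolated)
Conditions: Cs2CO3 (3 equiv), degassed DMF, rt then 50 °C, argon
Reagents that add atoms: none
Why: The cesium phenoxide of 10 adds through oxygen to a bromine-bearing beta carbon of the cross-conjugated dienone (C3, then C5) and the resulting enolate expels bromide, so each C–O bond of ring C arises by conjugate addition–elimination on a vinylogous acyl bromide and the sequence runs twice by way of 11. The closest known reaction type is the substitution of beta-halo enones and of halogenated quinone monoketals by phenoxides and alkoxides. No ring is closed and no stereocentre is formed, since the ketal carbon carries two identical methoxy groups. The step needs O- rather than C-arylation of the phenoxide and beta- rather than carbonyl attack on the dienone; the first is secured because both ortho carbons and the para carbon of the phenoxide are substituted, the second because only the two brominated carbons offer a leaving group for the enolate to expel while C2 and C6 are not electrophilic. The dimethyl ketal keeps the future central oxygen distinct from the C1 carbonyl, and the second substitution, slowed by the vinylogous ester character of 11, is driven by the slight excess of phenoxide and gentle warming.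

Step 7
Reactants: 12 3,5-bis[(2,2',4,4',6,6'-hexamethoxybiphenyl-3-yl)oxy]-4,4-dimethoxycyclohexa-2,5-dien-1-one
Product: 13 2,6-bis[(2,2',4,4',6,6'-hexamethoxybiphenyl-3-yl)oxy]-1,4-benzoquinone
Conditions: TsOH·H2O (0.2 equiv), acetone/H2O (10:1), rt
Reagents that add atoms: water, SMILES O
Why: Acid-catalysed hydrolysis of a quinone monoketal, which under mild acid should be faster than addition of water to the aryloxy-bearing enone carbons, so the two aryl ethers are retained.

Step 8
Reactants: 13 2,6-bis[(2,2',4,4',6,6'-hexamethoxybiphenyl-3-yl)oxy]-1,4-benzoquinone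
Product: 14 2,6-bis[(2,2',4,4',6,6'-hexamethoxybiphenyl-3-yl)oxy]benzene-1,4-diol
Conditions: Na2S2O4 (5 equiv), THF/H2O (1:1), rt, argon
Reagents that add atoms: none
Why: Dithionite reduction of a para-benzoquinone to the hydroquinone, under near-neutral conditions that touch neither the aryl ethers nor the methyl ethers.

Step 9
Reactants: 14 2,6-bis[(2,2',4,4',6,6'-hexamethoxybiphenyl-3-yl)oxy]benzene-1,4-diol
Product: 15 4-methoxy-2,6-bis[(2,2',4,4',6,6'-hexamethoxybiphenyl-3-yl)oxy]phenol
Conditions: MeI (1.05 equiv), K2CO3 (1.1 equiv), acetone, rt, argon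
Reagents that add atoms: iodomethane, SMILES CI
Why: Williamson ether synthesis, selective because the C4 hydroxyl is meta to both aryloxy groups and therefore both more acidic and far less hindered than the C1 hydroxyl, which is flanked and hydrogen-bonded by two bulky aryl ethers.

Step 10
Reactants: 15 4-methoxy-2,6-bis[(2,2',4,4',6,6'-hexamethoxybiphenyl-3-yl)oxy]phenol; 16 5-iodo-1,2,3-trimethoxybenzene (1.5 equiv)
Product: 17 5-methoxy-1,3-bis[(2,2',4,4',6,6'-hexamethoxybiphenyl-3-yl)oxy]-2-(3,4,5-trimethoxyphenoxy)benzene
Conditions: CuI (20 mol%), picolinic acid (40 mol%), K3PO4 (2 equiv), DMSO, 90 °C, argon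
Reagents that add atoms: none
Why: Ullmann-type diaryl ether synthesis catalysed by monovalent copper, using the CuI/picolinic acid/K3PO4 system known to accept 2,6-disubstituted phenols and electron-rich aryl iodides; the iodide has no ortho substituent and air is excluded to keep the electron-rich phenoxide from being oxidised.

Step 11
Reactants: 17 5-methoxy-1,3-bis[(2,2',4,4',6,6'-hexamethoxybiphenyl-3-yl)oxy]-2-(3,4,5-trimethoxyphenoxy)benzene
Product: 18 4-(3,4,5-trihydroxyphenoxy)-3,5-bis[(2,2',4,4',6,6'-hexahydroxybiphenyl-3-yl)oxy]phenol (CNP0279880.0)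
Conditions: BBr3 (40 equiv), CH2Cl2, −78 °C to rt; MeOH then H2O at 0 °C; work-up under argon
Reagents that add atoms: none
Why: Lewis acid-mediated cleavage of aryl methyl ethers by BBr3, which leaves diaryl ether and biaryl bonds intact and, used in large excess, should carry all sixteen demethylations to completion.

**Compound list**

1 | 2,6-dibromoanisole (1,3-dibromo-2-methoxybenzene) | COc1c(Br)cccc1Br | starting material
2 | 2-(3,5-dibromo-4-methoxyphenyl)-4,4,5,5-tetramethyl-1,3,2-dioxaborolane (formed in the flask in step 1) | COc1c(Br)cc(B2OC(C)(C)C(C)(C)O2)cc1Br | intermediate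
3 | 3,5-dibromo-4-methoxyphenol | COc1c(Br)cc(O)cc1Br | intermediate
4 | 3,5-dibromo-4,4-dimethoxycyclohexa-2,5-dien-1-one | O=C1C=C(Br)C(OC)(OC)C(Br)=C1 | intermediate
5 | 2,4,6-trimethoxybenzaldehyde | COc1cc(OC)c(C=O)c(OC)c1 | starting material
6 | 3-bromo-2,4,6-trimethoxybenzaldehyde | COc1cc(OC)c(C=O)c(OC)c1Br | intermediate
7 | 2,4,6-trimethoxyphenylboronic acid | COc1cc(OC)c(B(O)O)c(OC)c1 | starting material
8 | 2,2',4,4',6,6'-hexamethoxybiphenyl-3-carbaldehyde | COc1cc(OC)c(C=O)c(OC)c1-c1c(OC)cc(OC)cc1OC | intermediate
9 | 2,2',4,4',6,6'-hexamethoxybiphenyl-3-yl formate (formed in the flask in step 5) | COc1cc(OC)c(OC=O)c(OC)c1-c1c(OC)cc(OC)cc1OC | intermediate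
10 | 2,2',4,4',6,6'-hexamethoxybiphenyl-3-ol | COc1cc(OC)c(O)c(OC)c1-c1c(OC)cc(OC)cc1OC | intermediate
11 | 3-bromo-5-[(2,2',4,4',6,6'-hexamethoxybiphenyl-3-yl)oxy]-4,4-dimethoxycyclohexa-2,5-dien-1-one (formed in the flask in step 6) | O=C1C=C(Br)C(OC)(OC)C(Oc2c(OC)cc(OC)c(-c3c(OC)cc(OC)cc3OC)c2OC)=C1 | intermediate
12 | 3,5-bis[(2,2',4,4',6,6'-hexamethoxybiphenyl-3-yl)oxy]-4,4-dimethoxycyclohexa-2,5-dien-1-one | O=C1C=C(Oc2c(OC)cc(OC)c(-c3c(OC)cc(OC)cc3OC)c2OC)C(OC)(OC)C(Oc2c(OC)cc(OC)c(-c3c(OC)cc(OC)cc3OC)c2OC)=C1 | intermediate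
13 | 2,6-bis[(2,2',4,4',6,6'-hexamethoxybiphenyl-3-yl)oxy]-1,4-benzoquinone | O=C1C=C(Oc2c(OC)cc(OC)c(-c3c(OC)cc(OC)cc3OC)c2OC)C(=O)C(Oc2c(OC)cc(OC)c(-c3c(OC)cc(OC)cc3OC)c2OC)=C1 | intermediate
14 | 2,6-bis[(2,2',4,4',6,6'-hexamethoxybiphenyl-3-yl)oxy]benzene-1,4-diol | Oc1cc(Oc2c(OC)cc(OC)c(-c3c(OC)cc(OC)cc3OC)c2OC)c(O)c(Oc2c(OC)cc(OC)c(-c3c(OC)cc(OC)cc3OC)c2OC)c1 | intermediate
15 | 4-methoxy-2,6-bis[(2,2',4,4',6,6'-hexamethoxybiphenyl-3-yl)oxy]phenol | COc1cc(Oc2c(OC)cc(OC)c(-c3c(OC)cc(OC)cc3OC)c2OC)c(O)c(Oc2c(OC)cc(OC)c(-c3c(OC)cc(OC)cc3OC)c2OC)c1 | intermediate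
16 | 5-iodo-1,2,3-trimethoxybenzene | COc1cc(I)cc(OC)c1OC | starting material
17 | 5-methoxy-1,3-bis[(2,2',4,4',6,6'-hexamethoxybiphenyl-3-yl)oxy]-2-(3,4,5-trimethoxyphenoxy)benzene | COc1cc(Oc2c(OC)cc(OC)c(-c3c(OC)cc(OC)cc3OC)c2OC)c(Oc2cc(OC)c(OC)c(OC)c2)c(Oc2c(OC)cc(OC)c(-c3c(OC)cc(OC)cc3OC)c2OC)c1 | intermediate
18 | 4-(3,4,5-trihydroxyphenoxy)-3,5-bis[(2,2',4,4',6,6'-hexahydroxybiphenyl-3-yl)oxy]phenol (CNP0279880.0) | Oc1cc(O)c(-c2c(O)cc(O)c(Oc3cc(O)cc(Oc4c(O)cc(O)c(-c5c(O)cc(O)cc5O)c4O)c3Oc3cc(O)c(O)c(O)c3)c2O)c(O)c1 | target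

**Count and risks**

Total step count: 11. Longest linear sequence: 9 steps (steps 3 to 11, from 5 to 18).

Steps most likely to fail:

Step 6. The second addition–elimination may stall at the monoaryloxy stage, because 11 is a vinylogous ester and both reacting centres are crowded; electron transfer from the electron-rich phenoxide to the dienone may also consume material. The fallback forms the same two C–O bonds on an already aromatic ring C by copper catalysis. It sets out from 10. Commercial 2,6-dibromo-4-methoxyphenol would be benzylated (BnBr, K2CO3, DMF) to 2-(benzyloxy)-1,3-dibromo-5-methoxybenzene F1. A double Ullmann ether coupling of F1 with 10 (CuI, N,N-dimethylglycine, Cs2CO3, dioxane, 110 °C), the classical way of joining polymethoxyphenols to bromo-polymethoxybenzenes, should give 2-(benzyloxy)-5-methoxy-1,3-bis[(2,2',4,4',6,6'-hexamethoxybiphenyl-3-yl)oxy]benzene F2. Hydrogenolysis (H2, Pd/C, EtOAc/MeOH) would then free the central hydroxyl. The fallback comes back to the route at 15 and makes steps 7 to 9 unnecessary.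

Step 10. Ligand exchange and reductive elimination at copper may be too slow at an oxygen flanked by two bulky aryl ethers, and the phenoxide may instead be oxidised towards quinone 13. The fallback is a metal-free arylation by ligand coupling at trivalent iodine and sets out from 16. Oxidation of 16 (mCPBA, TsOH·H2O, MeCN) should give 5-[hydroxy(tosyloxy)iodo]-1,2,3-trimethoxybenzene F3. In the same flask F3 is condensed with 1,3,5-trimethoxybenzene to (3,4,5-trimethoxyphenyl)(2,4,6-trimethoxyphenyl)iodonium tosylate F4. The potassium phenoxide of 15 (t-BuOK, THF, 0 °C to rt) should then take up the 3,4,5-trimethoxyphenyl group, the more electron-rich 2,4,6-trimethoxyphenyl ligand leaving as its iodide. This reaction type is known to tolerate hindered phenols. The fallback comes back to the route at 17.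

Step 4. Protodeboronation of 7 may outrun the slow transmetalation and reductive elimination needed for a biaryl with four ortho methoxy groups. The fallback is a Negishi coupling with an arylzinc reagent, which cannot be protodemetalated under anhydrous conditions, and it sets out from 6. 1,3,5-Trimethoxybenzene would be lithiated (n-BuLi, THF, 0 °C to rt) to (2,4,6-trimethoxyphenyl)lithium F5 and transmetalated with ZnCl2 to (2,4,6-trimethoxyphenyl)zinc chloride F6. F6 would be coupled with 6 (Pd(OAc)2, SPhos, THF, 60 °C); arylzinc halides do not add to the aldehyde under these conditions. The fallback comes back to the route at 8.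

**Further compounds**

F1 | step 6 | 2-(benzyloxy)-1,3-dibromo-5-methoxybenzene | COc1cc(Br)c(OCc2ccccc2)c(Br)c1
F2 | step 6 | 2-(benzyloxy)-5-methoxy-1,3-bis[(2,2',4,4',6,6'-hexamethoxybiphenyl-3-yl)oxy]benzene | COc1cc(Oc2c(OC)cc(OC)c(-c3c(OC)cc(OC)cc3OC)c2OC)c(OCc2ccccc2)c(Oc2c(OC)cc(OC)c(-c3c(OC)cc(OC)cc3OC)c2OC)c1
F3 | step 10 | 5-[hydroxy(tosyloxy)iodo]-1,2,3-trimethoxybenzene | COc1cc(I(O)OS(=O)(=O)c2ccc(C)cc2)cc(OC)c1OC
F4 | step 10 | (3,4,5-trimethoxyphenyl)(2,4,6-trimethoxyphenyl)iodonium tosylate | COc1cc([I+]c2c(OC)cc(OC)cc2OC)cc(OC)c1OC.Cc1ccc(S(=O)(=O)[O-])cc1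
F5 | step 4 | (2,4,6-trimethoxyphenyl)lithium | [Li]c1c(OC)cc(OC)cc1OC
F6 | step 4 | (2,4,6-trimethoxyphenyl)zinc chloride | Cl[Zn]c1c(OC)cc(OC)cc1OC
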